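The numbers in the tables are simulated from invented constants; the scatter is artificial.

The constants are not given, so you read the one that matters from the earlier runs, working in fractions of the starting material charged.

| flask | starting material | reagent | remark | time |
|---|---|---|---|---|
| alpha | 20 mM | 0.95 equiv | run made earlier |  |
| delta | 20 mM | 0.47 equiv | run made earlier |  |
| gamma | 20 mM | 0.71 equiv | run made earlier |  |
| eta | 10 mM | 0.95 equiv | run made earlier |  |
| oak | 20 mM (fed, over 2.00 min) | 0.950 equiv | all but starting material at the start; starting material goes in evenly over 2.00 min, the run ends at 4.0 min | 4.0 min |
| alder | 20 mM | 0.950 equiv (fed, over 2.00 min) | all but reagent at the start; reagent goes in evenly over 2.00 min, the run ends at 4.0 min | 4.0 min |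
| ash | 20 mM | 0.950 equiv | a single well-mixed tank run continuously and read at steady state, 4.0 min in it on average |  |
| maple | 20 mM | 0.950 equiv | a closed flask charged with all of it at once and left for 4.0 min | 4.0 min |

| run | time / min | single product / % | double product / % |
|---|---|---|---|
| alpha | 0.500 | 57.6 | 3.0 |
| alpha | 1.00 | 55.5 | 4.1 |
| alpha | 1.50 | 54.6 | 5.2 |
| alpha | 2.50 | 52.9 | 6.8 |
| alpha | 3.00 | 52.2 | 6.9 |
| alpha | 4.00 | 50.7 | 7.9 |
| delta | 0.333 | 30.0 | 0 |
| delta | 0.667 | 25.9 | 0.3 |
| delta | 1.00 | 21.3 | 0.3 |
| delta | 1.33 | 17.1 | 0.6 |
| delta | 1.50 | 15.5 | 0.7 |
| delta | 2.00 | 12.4 | 0.8 |
| delta | 2.50 | 9.6 | 1.0 |
| gamma | 0.333 | 44.9 | 1.3 |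
| gamma | 0.667 | 42.9 | 1.6 |
| gamma | 1.00 | 40.6 | 2.1 |
| gamma | 1.33 | 38.5 | 2.3 |
| gamma | 1.50 | 37.9 | 2.0 |
| gamma | 2.00 | 35.6 | 2.1 |
| gamma | 2.50 | 34.8 | 2.0 |
| eta | 0.200 | 43.3 | 0.8 |
| eta | 0.333 | 51.3 | 1.0 |
| eta | 0.667 | 57.0 | 2.9 |
| eta | 1.33 | 57.4 | 3.5 |
| eta | 2.50 | 54.9 | 5.3 |

(standard deviation of a reading: 0.3 percentage points)

- a species is counted by the starting material in it: one side product counts as two
- the stated concentrations are those of everything mixed, before any reaction; amounts are the same in each set-up
- the numbers in the tables scatter with a standard deviation of 0.3 percentage points
- the feed brings no volume worth counting
- the earlier runs were made in a closed, stirred flask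
- the share counts what is present at the end, not what went on to other products

- order of the set-ups by the share of single product in all that became single product or double product or tris adduct or side product, at the outlet or at the end, highest first (oak / alder / ash / maple)
- share of single product in all that became single product or double product or tris adduct or side product, at the outlet or at the end, oak
- share of single product in all that became single product or double product or tris adduct or side product, at the outlet or at the end, alder
- share of single product in all that became single product or double product or tris adduct or side product, at the outlet or at the end, ash
- share of single product in all that became single product or double product or tris adduct or side product, at the outlet or at the end, maple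

Begin with the main step by itself: starting material and reagent give single product. In that picture single product reaches the reagent's 0.950 equiv of the charge, nothing else forms, and the vessel does not matter.

Now add the second step, in which starting material and single product give side product. The delta run shows it best, since it was charged short of reagent. I take its reagent as consumed by the first reading. Each side step then removes one of each, so starting material stays ahead of single product by a fixed fraction, d = 0.0600. Integrating the second-order law between delta's first and last readings gives

κ = ln[ m(first)·(m(last) + d) / ((m(first) + d)·m(last)) ] / (d·Δt) = 2.33 /min

This κ, the side rate, is the pseudo-first-order rate at which single product would be lost beside the whole charge of starting material. It grows with the charge, so for second-order steps at equal equivalents the contact κt sets the composition. The eta run tests this. With half the charge, its 54.9% at 2.50 min should match alpha at 1.25 min, and alpha reads 55.5% and 54.6% on either side.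

Alpha's highest reading is its first, at a contact of 1.17. A feed lasting 2.00 min stretches that to 4.66.

Last come the slow steps. In alpha, what is neither single nor double product goes from 39.4% to 41.4%, so I freeze the side loss and let single product drift down into double product. My maple is then alpha's 50.7%. I put oak next, with reagent waiting for each portion of starting material, then ash, then alder.

The forecast gave maple > oak > ash > alder, with oak 48%, alder 34%, ash 36% and maple 51%, noting that “Alder keeps starting material in excess while single product builds up”.

The flask gives maple > oak > ash > alder: oak 43.1%, alder 31.3%, ash 34.0%, maple 51.1%.

    reagent + double product → tris adduct (k = 0.790 /M/s)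
    starting material + reagent → single product (k = 8.50 /M/s)
    starting material + single product → side product (k = 1.80 /M/s)
    reagent + single product → double product (k = 0.370 /M/s)
    single product → over-reaction product (k = 7.90 × 10⁻⁵ /s)

Part of what separates alder from maple is the slow dosing of reagent, which takes the share from 51.1% to 31.3%. With the side step taken away, alder minus maple goes from −20 percentage points to 0.12 points. Side product in alder stands at 57.8% when the feed ends, against 39.1% at the end of maple. In the neighbour with 5.0 mM of starting material, the side rate falls to 0.583 /min, so its 4.0 min equals alpha's 1.00 min, where alpha reads 55.5%. That neighbour ends with 55.6% single product.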